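**Plan**

- Numbering: C1 is the benzylic carbon, C2 the carbinol carbon, C17 the chain end. The retrosynthesis cuts C6–C7 (as a C6=C7 Wittig alkene), then the C2–O bond (Baeyer–Villiger oxygen insertion), then the C1–aryl link (aldol condensation, exocyclic C=C).
- Enabling feature: the C2 hydroxyl oxygen is 1,5 to C6, so O–C2–C3–C4–C5–C6 can be held as a six-membered ring (δ-lactone, then δ-lactol, a tetrahydropyran with C6 as the anomeric carbon). That ring is the Baeyer–Villiger product of a 2-(arylmethyl)cyclopentanone, so the five carbons of cyclopentanone become C2–C6.
- Forward order: cyclopentanone and 3-hydroxy-5-methoxybenzaldehyde give the arylidene ketone, then the benzyl ketone (cyclopentane ring), then the δ-lactone by enzymatic ring expansion, then the lactol. A ring-opening Wittig reaction joins the C11 chain at C6, and hydrogenation finishes.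
- Stereochemistry: the only stereocentre (C2, R) is selected by a Baeyer–Villiger monooxygenase in a kinetic resolution of the racemic ketone (migration with retention) and is not touched afterwards.
- The temporary ring also protects the C2 hydroxyl, so no protecting groups are used; the helper alkene is removed in the last step.

Key step: step 5

Assumption: the monooxygenase of step 3 is picked from a cyclohexanone-monooxygenase-type panel for conversion of the (R)-ketone, the enantiomer this enzyme family is expected to prefer in 2-substituted cyclopentanones of this spatial series.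

**Step 1**
Reactants: 1 cyclopentanone; 2 3-hydroxy-5-methoxybenzaldehyde
Product: 3 (E)-2-(3-hydroxy-5-methoxybenzylidene)cyclopentan-1-one
Conditions: 1 (5 equiv), NaOH (2.2 equiv), EtOH–H2O, 0 °C to rt; then aq HCl to pH 5
Reagents that add atoms: none
Why: Crossed aldol (Claisen–Schmidt) condensation in which the aldehyde has no α-hydrogen, the excess of cyclopentanone should hold back a second condensation at C5, and dehydration of the aldol should give the conjugated E-enone without forming a stereocentre.

**Step 2**
Reactants: 3 (E)-2-(3-hydroxy-5-methoxybenzylidene)cyclopentan-1-one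
Product: 4 rac-2-(3-hydroxy-5-methoxybenzyl)cyclopentan-1-one
Conditions: H2 (1 atm), 5% Pd/C, EtOAc, rt, stopped after one equivalent of H2
Reagents that add atoms: none
Why: Heterogeneous catalytic hydrogenation should reduce the aryl-conjugated enone C=C much faster than the ketone or the arene, and the new ring stereocentre is formed as the racemate on purpose because step 3 resolves it.

**Step 3**
Reactants: 4 rac-2-(3-hydroxy-5-methoxybenzyl)cyclopentan-1-one
Product: 5 (R)-6-(3-hydroxy-5-methoxybenzyl)tetrahydro-2H-pyran-2-one
Conditions: CHMO-type Baeyer–Villiger monooxygenase (cell-free extract), NADP+ (cat), glucose dehydrogenase, D-glucose, air, phosphate buffer pH 8, 5% MeOH, 25 °C, stopped near half conversion; lactone separated from unreacted ketone by chromatography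
Reagents that add atoms: dioxygen (O=O)
Why: Enzymatic Baeyer–Villiger oxidation run as a kinetic resolution, in which the flavin peroxide of the monooxygenase should add to the carbonyl of the (R)-ketone only and the more substituted ring carbon migrates with retention, so the C–O stereocentre is the enzyme-selected C2 centre of the ketone, while the electron-rich phenol ring that a peracid could attack is left alone.

**Step 4**
Reactants: 5 (R)-6-(3-hydroxy-5-methoxybenzyl)tetrahydro-2H-pyran-2-one
Product: 6 (6R)-6-(3-hydroxy-5-methoxybenzyl)tetrahydro-2H-pyran-2-ol (both anomers)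
Conditions: DIBAL-H (2.3 equiv), CH2Cl2, −78 °C; aq Rochelle salt
Reagents that add atoms: none
Why: Partial reduction of a lactone by DIBAL-H at low temperature should stop at the aluminium hemiacetal and give the lactol on work-up, with one extra equivalent taken by the phenol, the carbinol stereocentre untouched and the new anomeric centre formed as a mixture that step 5 destroys.

**Step 5**
Reactants: 6 (6R)-6-(3-hydroxy-5-methoxybenzyl)tetrahydro-2H-pyran-2-ol; 7 undecyl(triphenyl)phosphonium bromide
Product: 10 (2R,6Z)-1-(3-hydroxy-5-methoxyphenyl)heptadec-6-en-2-ol, via undecylidene(triphenyl)phosphorane 8 (not isolated), via (R)-5-hydroxy-6-(3-hydroxy-5-methoxyphenyl)hexanal 9 (not isolated)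
Conditions: 7 (3.5 equiv), KHMDS (3.4 equiv), THF, 0 °C; then 6, 0 °C to rt; aq NH4Cl
Reagents that add atoms: none
Why: Base converts lactol 6 into its alkoxide, which is in ring–chain equilibrium with the open hydroxy aldehyde 9 (present as its dianion); the non-stabilised ylide 8 adds to this aldehyde carbon (C6) to give an oxaphosphetane whose cycloreversion forms the C6=C7 double bond and triphenylphosphine oxide and so drains the equilibrium toward the open chain. The closest known reaction type is the Wittig olefination of five- and six-membered lactols by non-stabilised alkylidenephosphoranes in the presence of free hydroxyl groups. No ring is closed: the tetrahydropyran ring is opened at the anomeric C6–O bond, which in the same event sets the C2 hydroxyl free, so the ring has served both as carbonyl mask and as protecting group. No stereocentre is formed; the alkene should be mainly Z, which is of no consequence because step 6 removes it, and the C2 centre cannot epimerise because its C–O bond is not broken and it is not α to the carbonyl. The selectivity needed is chemoselectivity beside two acidic O–H groups, and it is secured by the excess of base and ylide, which turns the phenol and the lactol OH into a phenoxide and an alkoxide that are inert to the ylide and leaves the unmasked aldehyde as the only electrophile.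

**Step 6**
Reactants: 10 (2R,6Z)-1-(3-hydroxy-5-methoxyphenyl)heptadec-6-en-2-ol
Product: 11 (R)-1-(3-hydroxy-5-methoxyphenyl)heptadecan-2-ol
Conditions: H2 (1 atm), 10% Pd/C, EtOAc, rt
Reagents that add atoms: none
Why: Heterogeneous hydrogenation should saturate the isolated disubstituted alkene while leaving the arene, the aryl methyl ether and the non-benzylic secondary alcohol intact, so any E/Z mixture converges on the target with the C2 stereocentre unchanged.

**Compound list**

1 | cyclopentanone | O=C1CCCC1 | starting material
2 | 3-hydroxy-5-methoxybenzaldehyde | O=Cc1cc(O)cc(OC)c1 | starting material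
3 | (E)-2-(3-hydroxy-5-methoxybenzylidene)cyclopentan-1-one | O=C1CCC/C1=C\c1cc(O)cc(OC)c1 | intermediate
4 | rac-2-(3-hydroxy-5-methoxybenzyl)cyclopentan-1-one | O=C1CCCC1Cc1cc(O)cc(OC)c1 | intermediate
5 | (R)-6-(3-hydroxy-5-methoxybenzyl)tetrahydro-2H-pyran-2-one | O=C1CCC[C@H](Cc2cc(O)cc(OC)c2)O1 | intermediate
6 | (6R)-6-(3-hydroxy-5-methoxybenzyl)tetrahydro-2H-pyran-2-ol (both anomers) | OC1CCC[C@H](Cc2cc(O)cc(OC)c2)O1 | intermediate
7 | undecyl(triphenyl)phosphonium bromide | CCCCCCCCCCC[P+](c1ccccc1)(c1ccccc1)c1ccccc1.[Br-] | starting material
8 | undecylidene(triphenyl)phosphorane (not isolated) | CCCCCCCCCCC=P(c1ccccc1)(c1ccccc1)c1ccccc1 | intermediate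
9 | (R)-5-hydroxy-6-(3-hydroxy-5-methoxyphenyl)hexanal (not isolated) | O=CCCC[C@@H](O)Cc1cc(O)cc(OC)c1 | intermediate
10 | (2R,6Z)-1-(3-hydroxy-5-methoxyphenyl)heptadec-6-en-2-ol | CCCCCCCCCC/C=C\CCC[C@@H](O)Cc1cc(O)cc(OC)c1 | intermediate
11 | (R)-1-(3-hydroxy-5-methoxyphenyl)heptadecan-2-ol | CCCCCCCCCCCCCCC[C@@H](O)Cc1cc(O)cc(OC)c1 | target

**Step count**

Total steps: 6. Longest linear sequence: 6 steps (1 to 6).

**Steps most likely to fail**

Step 3. The enzyme may discriminate poorly between the two ketone enantiomers, or turn over the phenolic substrate slowly, which would erode the enantiomeric purity or the conversion to the lactone. The fallback sets the stereocentre by asymmetric hydrogenation and inserts the oxygen chemically. It sets out from 3 and comes back to the route at 6. Acetylation of 3 (Ac2O, pyridine) should give (E)-3-methoxy-5-[(2-oxocyclopentylidene)methyl]phenyl acetate F1. Iridium-catalysed asymmetric hydrogenation of the exocyclic enone C=C (chiral phosphine–oxazoline ligand, H2, CH2Cl2; ligand enantiomer chosen for the R product) should give (R)-3-methoxy-5-[(2-oxocyclopentyl)methyl]phenyl acetate F2. Peracid Baeyer–Villiger oxidation (mCPBA, NaHCO3, CH2Cl2), with migration of the secondary carbon under retention and the acetate tempering the ring against the peracid, should give (R)-3-methoxy-5-[(6-oxotetrahydro-2H-pyran-2-yl)methyl]phenyl acetate F3. Excess DIBAL-H at −78 °C should then reduce the lactone to the lactol and cleave the aryl acetate in the same operation, giving 6.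

Step 5. The phenoxide/alkoxide dianion may aggregate or precipitate and ring opening may be slow, so that the ylide is consumed by proton transfer instead of olefination. The fallback makes the same C6–C7 bond by acyl substitution and then removes the carbonyl. It sets out from 5 and comes back at 11. Aminolysis of lactone 5 with N,O-dimethylhydroxylamine hydrochloride and Me3Al should give (R)-5-hydroxy-6-(3-hydroxy-5-methoxyphenyl)-N-methoxy-N-methylhexanamide F4. Excess undecylmagnesium bromide in THF should give (R)-2-hydroxy-1-(3-hydroxy-5-methoxyphenyl)heptadecan-6-one F5. Wolff–Kishner reduction under Huang-Minlon conditions (hydrazine hydrate, KOH, diethylene glycol, 120 then 200 °C) should pass through (R)-6-hydrazinylidene-1-(3-hydroxy-5-methoxyphenyl)heptadecan-2-ol F6 and deliver 11 directly.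

Step 1. A second condensation at C5 of the first-formed enone and self-condensation of cyclopentanone under hydroxide may lower the yield of the mono-arylidene ketone. The fallback uses a preformed enamine as the nucleophile (Stork enamine condensation). It sets out from 1 and comes back at 3. Cyclopentanone and morpholine (cat TsOH, toluene, Dean–Stark) should give 4-(cyclopent-1-en-1-yl)morpholine F7. Heating F7 with 2 in toluene, followed by hydrolysis with aq HCl, should give 3; the mono-adduct is a poorer nucleophile at this stage, so the second condensation should be suppressed.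

**Further compounds**

F1 | step 3 | (E)-3-methoxy-5-[(2-oxocyclopentylidene)methyl]phenyl acetate | O=C1CCC/C1=C\c1cc(OC(C)=O)cc(OC)c1
F2 | step 3 | (R)-3-methoxy-5-[(2-oxocyclopentyl)methyl]phenyl acetate | O=C1CCC[C@@H]1Cc1cc(OC(C)=O)cc(OC)c1
F3 | step 3 | (R)-3-methoxy-5-[(6-oxotetrahydro-2H-pyran-2-yl)methyl]phenyl acetate | O=C1CCC[C@H](Cc2cc(OC(C)=O)cc(OC)c2)O1
F4 | step 5 | (R)-5-hydroxy-6-(3-hydroxy-5-methoxyphenyl)-N-methoxy-N-methylhexanamide | CON(C)C(=O)CCC[C@@H](O)Cc1cc(O)cc(OC)c1
F5 | step 5 | (R)-2-hydroxy-1-(3-hydroxy-5-methoxyphenyl)heptadecan-6-one | CCCCCCCCCCCC(=O)CCC[C@@H](O)Cc1cc(O)cc(OC)c1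
F6 | step 5 | (R)-6-hydrazinylidene-1-(3-hydroxy-5-methoxyphenyl)heptadecan-2-ol | CCCCCCCCCCCC(=NN)CCC[C@@H](O)Cc1cc(O)cc(OC)c1
F7 | step 1 | 4-(cyclopent-1-en-1-yl)morpholine | C1=C(CCC1)N1CCOCC1
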